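**Retrosynthetic overview**

1. Numbering: chain C1 (CH2 on S) to C9 (CH2 on ring A); ring A is the 1,2,6-trimethylcyclohex-2-enyl ring with quaternary C10 and C11H(CH3). Last disconnection S–C1: 26 ⇐ allylic bromide 23 + hypotaurocyamine 25 (sulfinate S-alkylation).
2. Key disconnection C5–C6 (together with C7–CH3): silyl ether 21 ⇐ ring alkyne 11 + Me3Al + homoallylic iodide 18, three components joined in one pot by Zr-catalysed syn-methylalumination, Al→Zn exchange and Pd-catalysed alkenyl–alkyl coupling.
3. Feature that makes this possible: the (E)-trisubstituted alkene C6=C7, with CH3 on C7 cis to the C6–C5 bond and one H on C6. This 2-methylalk-1-enyl unit is the imprint of a terminal alkyne C6≡C7 after syn addition of CH3–metal and retentive replacement of the metal on C6 by the C5 methylene.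
4. 11 ⇐ 2-methylcyclohex-2-en-1-one (1): Cu-catalysed asymmetric conjugate methylation/enolate allylation sets C11 and C10, enol triflate methylation gives the ring alkene, and the allyl group is homologated to the butynyl chain. 18 ⇐ silylated but-3-yn-1-ol 12 by a second methylalumination/hydroxymethylation.
5. Rings: ring A is the only ring; it is not closed in the route but comes as the six-membered ring of 1.

Key step: step 11

Assumption: the target is taken as the free guanidine base of the given SMILES, so the last step ends with a basic work-up.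

**Route**

Step 1
Reactants: 1 2-methylcyclohex-2-en-1-one
Product: 4 (2S,3R)-2,3-dimethyl-2-(prop-2-en-1-yl)cyclohexan-1-one, via dimethylaluminium enolate 2 (not isolated), via lithium aluminate enolate 3 (not isolated)
Conditions: Me3Al (1.4 equiv), Cu(O2C-2-thienyl) (2 mol%), chiral phosphoramidite ligand L* (4 mol%, enantiomer that gives the 3R adduct), Et2O, −30 °C; then THF, MeLi (1.4 equiv), DMPU, allyl iodide (3 equiv), −30 °C → rt
Reagents that add atoms: trimethylaluminium C[Al](C)C; allyl iodide C=CCI
Why: Cu-catalysed asymmetric conjugate addition of Me3Al sets C3 (R) under ligand control, and SN2 allylation of the derived aluminate enolate should occur anti to the pseudoaxial C3 methyl group, setting the quaternary C2 (S) with the two methyl groups cis (tandem conjugate addition–enolate alkylation).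

Step 2
Reactants: 4 (2S,3R)-2,3-dimethyl-2-(prop-2-en-1-yl)cyclohexan-1-one
Product: 6 (5R,6S)-5,6-dimethyl-6-(prop-2-en-1-yl)cyclohex-1-en-1-yl trifluoromethanesulfonate, via potassium enolate 5 (not isolated)
Conditions: KN(SiMe3)2, THF, −78 °C; then PhNTf2, −78 °C → 0 °C
Reagents that add atoms: N-phenylbis(trifluoromethanesulfonimide) O=S(=O)(N(c1ccccc1)S(=O)(=O)C(F)(F)F)C(F)(F)F
Why: Deprotonation can occur only at C6 because C2 is quaternary, and O-triflation of the potassium enolate gives one regioisomeric enol triflate without touching the stereocentres (enol triflate formation).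

Step 3
Reactants: 6 (5R,6S)-5,6-dimethyl-6-(prop-2-en-1-yl)cyclohex-1-en-1-yl trifluoromethanesulfonate
Product: 7 (5R,6S)-1,5,6-trimethyl-6-(prop-2-en-1-yl)cyclohex-1-ene
Conditions: MeMgBr (1.5 equiv), Fe(acac)3 (5 mol%), THF/NMP, −30 °C → 0 °C
Reagents that add atoms: methylmagnesium bromide C[Mg]Br
Why: Fe(acac)3-catalysed Kumada-type cross-coupling of enol triflates with MeMgBr is fast at low temperature and should tolerate the neighbouring quaternary centre and the terminal alkene, installing the ring vinyl methyl group.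

Step 4
Reactants: 7 (5R,6S)-1,5,6-trimethyl-6-(prop-2-en-1-yl)cyclohex-1-ene
Product: 9 3-[(1S,6R)-1,2,6-trimethylcyclohex-2-en-1-yl]propan-1-ol, via B-alkyl-9-BBN adduct 8 (not isolated)
Conditions: 9-BBN, THF, 0 °C → rt; then NaOH, H2O2, 0 °C → rt
Reagents that add atoms: hydrogen peroxide OO
Why: 9-BBN hydroborates the monosubstituted terminal alkene far faster than the trisubstituted ring alkene and places boron on the terminal carbon, so oxidation gives the primary alcohol (anti-Markovnikov hydroboration–oxidation).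

Step 5
Reactants: 9 3-[(1S,6R)-1,2,6-trimethylcyclohex-2-en-1-yl]propan-1-ol
Product: 10 3-[(1S,6R)-1,2,6-trimethylcyclohex-2-en-1-yl]propanal
Conditions: Dess–Martin periodinane, NaHCO3, CH2Cl2, 0 °C → rt
Reagents that add atoms: none
Why: Buffered Dess–Martin oxidation converts the primary alcohol into the aldehyde without acid-promoted migration of the ring alkene.

Step 6
Reactants: 10 3-[(1S,6R)-1,2,6-trimethylcyclohex-2-en-1-yl]propanal
Product: 11 (5R,6S)-6-(but-3-yn-1-yl)-1,5,6-trimethylcyclohex-1-ene
Conditions: dimethyl (1-diazo-2-oxopropyl)phosphonate, K2CO3, MeOH, 0 °C → rt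
Reagents that add atoms: dimethyl (1-diazo-2-oxopropyl)phosphonate CC(=O)C(=[N+]=[N-])P(=O)(OC)OC
Why: The Ohira–Bestmann variant of the Seyferth–Gilbert homologation converts the non-epimerisable aldehyde into the terminal alkyne under mild basic conditions through the diazomethylphosphonate generated in the flask.

Step 7
Reactants: 12 tert-butyl(but-3-yn-1-yloxy)dimethylsilane
Product: 15 (2E)-5-{[tert-butyl(dimethyl)silyl]oxy}-3-methylpent-2-en-1-ol, via alkenyldimethylalane 13 (not isolated), via lithium alkenylalanate 14 (not isolated)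
Conditions: Me3Al (2 equiv), Cp2ZrCl2 (0.25 equiv), CH2Cl2, 0 °C → rt; volatiles removed; n-BuLi, hexane/THF, −30 °C; (CH2O)n, THF, rt
Reagents that add atoms: trimethylaluminium C[Al](C)C; formaldehyde (as paraformaldehyde) C=O
Why: Zr-catalysed syn-methylalumination (Negishi carboalumination) of the terminal alkyne places CH3 on the internal and Al on the terminal carbon, and the derived alanate adds to formaldehyde with retention, fixing the (E)-C2=C3 alkene.

Step 8
Reactants: 15 (2E)-5-{[tert-butyl(dimethyl)silyl]oxy}-3-methylpent-2-en-1-ol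
Product: 16 tert-butyl{[(3E)-5-{[tert-butyl(diphenyl)silyl]oxy}-3-methylpent-3-en-1-yl]oxy}dimethylsilane
Conditions: TBDPSCl, imidazole, CH2Cl2, rt
Reagents that add atoms: tert-butyl(chloro)diphenylsilane CC(C)(C)[Si](Cl)(c1ccccc1)c1ccccc1
Why: Standard silylation of the primary allylic alcohol gives a TBDPS ether that should survive the acidic removal of the TBS group and the organometallic key step.

Step 9
Reactants: 16 tert-butyl{[(3E)-5-{[tert-butyl(diphenyl)silyl]oxy}-3-methylpent-3-en-1-yl]oxy}dimethylsilane
Product: 17 (3E)-5-{[tert-butyl(diphenyl)silyl]oxy}-3-methylpent-3-en-1-ol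
Conditions: camphorsulfonic acid (cat.), MeOH/CH2Cl2, 0 °C
Reagents that add atoms: none
Why: Under mild Brønsted acid in methanol a primary TBS ether is solvolysed much faster than the bulkier TBDPS ether, which should free only the homoallylic alcohol (selective desilylation).

Step 10
Reactants: 17 (3E)-5-{[tert-butyl(diphenyl)silyl]oxy}-3-methylpent-3-en-1-ol
Product: 18 tert-butyl{[(2E)-5-iodo-3-methylpent-2-en-1-yl]oxy}diphenylsilane
Conditions: I2, PPh3, imidazole, CH2Cl2, 0 °C → rt
Reagents that add atoms: iodine [I][I]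
Why: Appel-type iodination converts the primary alcohol into the primary iodide by SN2 displacement under near-neutral conditions that leave the silyl ether and the alkene geometry intact.

Step 11
Reactants: 11 (5R,6S)-6-(but-3-yn-1-yl)-1,5,6-trimethylcyclohex-1-ene; 18 tert-butyl{[(2E)-5-iodo-3-methylpent-2-en-1-yl]oxy}diphenylsilane
Product: 21 tert-butyl{[(2E,6E)-3,7-dimethyl-9-[(1S,6R)-1,2,6-trimethylcyclohex-2-en-1-yl]nona-2,6-dien-1-yl]oxy}diphenylsilane, via alkenyldimethylalane 19 (not isolated), via alkenylzinc chloride 20 (not isolated)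
Conditions: 11 (1.3 equiv), Me3Al (2 equiv), Cp2ZrCl2 (0.25 equiv), CH2Cl2, 0 °C → rt; volatiles (excess Me3Al) removed in vacuo; THF, ZnCl2, 0 °C; then 18 (1.0 equiv), Pd2(dba)3 (2 mol%), P(c-C5H9)3 (8 mol%), N-methylimidazole, THF/NMP, rt → 60 °C
Reagents that add atoms: trimethylaluminium C[Al](C)C
Why: Proposed new method: Cp2ZrCl2-catalysed syn-methylalumination of the terminal alkyne of 11 should deliver CH3 to the internal carbon (C7) and Al to the terminal carbon (C6), Al→Zn exchange with ZnCl2 should give the alkenylzinc chloride 20, and SN2-type oxidative addition of the zerovalent palladium–trialkylphosphine catalyst to the primary C–I bond of 18, transmetalation and reductive elimination should then form the C6–C5 bond. The closest known reaction types are the Zr-catalysed carboalumination/Pd-catalysed cross-coupling sequence with aryl, alkenyl and allyl halides and the Pd/trialkylphosphine-catalysed Negishi coupling of alkenylzinc halides with unactivated primary alkyl iodides; the new element is their merger into a one-pot union with an unactivated alkyl electrophile. No ring is closed and no stereocentre is created; the (E) geometry of C6=C7 follows from the syn addition of CH3 and Al and from retention at the sp2 carbon in both transmetalations and in the reductive elimination. The step needs regioselective methylalumination (secured by the terminal alkyne, CH3 going to the substituted carbon), chemoselectivity (the trisubstituted ring alkene, the stereocentres and the silyl ether are inert, and excess Me3Al is removed so that alkenyl rather than methyl is transferred) and coupling faster than β-hydride elimination of the homoallylpalladium intermediate (secured by the bulky electron-rich P(c-C5H9)3 and the N-methylimidazole-activated zinc reagent).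

Step 12
Reactants: 21 tert-butyl{[(2E,6E)-3,7-dimethyl-9-[(1S,6R)-1,2,6-trimethylcyclohex-2-en-1-yl]nona-2,6-dien-1-yl]oxy}diphenylsilane
Product: 22 (2E,6E)-3,7-dimethyl-9-[(1S,6R)-1,2,6-trimethylcyclohex-2-en-1-yl]nona-2,6-dien-1-ol
Conditions: TBAF, THF, 0 °C → rt
Reagents that add atoms: none
Why: Fluoride cleaves the Si–O bond of the TBDPS ether selectively (fluoride desilylation) and should leave the three alkenes untouched.

Step 13
Reactants: 22 (2E,6E)-3,7-dimethyl-9-[(1S,6R)-1,2,6-trimethylcyclohex-2-en-1-yl]nona-2,6-dien-1-ol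
Product: 23 (5R,6S)-6-[(3E,7E)-9-bromo-3,7-dimethylnona-3,7-dien-1-yl]-1,5,6-trimethylcyclohex-1-ene
Conditions: CBr4, PPh3, CH2Cl2, 0 °C; used crude
Reagents that add atoms: tetrabromomethane BrC(Br)(Br)Br
Why: The Appel reaction converts primary allylic alcohols into allylic bromides under neutral conditions, which should avoid allylic transposition, E/Z isomerisation and acid-induced polyene cyclisation.

Step 14
Reactants: 24 hypotaurine (2-aminoethanesulfinic acid)
Product: 25 hypotaurocyamine (2-guanidinoethanesulfinic acid, zwitterion)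
Conditions: 1H-pyrazole-1-carboxamidine hydrochloride, NaOH (1.0 equiv), H2O (degassed), rt, argon
Reagents that add atoms: 1H-pyrazole-1-carboxamidine hydrochloride Cl.N=C(N)n1cccn1
Why: The free amino group of hypotaurine attacks the amidine carbon and expels pyrazole (amine guanidinylation), while the sulfinate should stay untouched under oxygen-free conditions.

Step 15
Reactants: 23 (5R,6S)-6-[(3E,7E)-9-bromo-3,7-dimethylnona-3,7-dien-1-yl]-1,5,6-trimethylcyclohex-1-ene; 25 hypotaurocyamine
Product: 26 Agelasidine C, 2-(2-{[(2E,6E)-3,7-dimethyl-9-[(1S,6R)-1,2,6-trimethylcyclohex-2-en-1-yl]nona-2,6-dien-1-yl]sulfonyl}ethyl)guanidine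
Conditions: DMF/H2O (degassed), rt, argon; then aqueous NaOH work-up
Reagents that add atoms: none
Why: SN2 S-alkylation of the soft sulfinate sulfur by the primary allylic bromide should give the allylic sulfone with retention of the (E)-C2=C3 geometry, the protonated guanidinium being non-nucleophilic (sulfinate alkylation).

**Compound list**

1 | 2-methylcyclohex-2-en-1-one | CC1=CCCCC1=O | starting material
2 | dimethylaluminium (3R)-2,3-dimethylcyclohex-1-en-1-olate | C[Al](C)OC1=C(C)[C@H](C)CCC1 | intermediate
3 | lithium trimethyl[(3R)-2,3-dimethylcyclohex-1-en-1-olato]aluminate | [Li+].C[Al-](C)(C)OC1=C(C)[C@H](C)CCC1 | intermediate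
4 | (2S,3R)-2,3-dimethyl-2-(prop-2-en-1-yl)cyclohexan-1-one | O=C1CCC[C@@H](C)[C@]1(C)CC=C | intermediate
5 | potassium (5R,6S)-5,6-dimethyl-6-(prop-2-en-1-yl)cyclohex-1-en-1-olate | [K+].[O-]C1=CCC[C@@H](C)[C@]1(C)CC=C | intermediate
6 | (5R,6S)-5,6-dimethyl-6-(prop-2-en-1-yl)cyclohex-1-en-1-yl trifluoromethanesulfonate | O=S(=O)(OC1=CCC[C@@H](C)[C@]1(C)CC=C)C(F)(F)F | intermediate
7 | (5R,6S)-1,5,6-trimethyl-6-(prop-2-en-1-yl)cyclohex-1-ene | CC1=CCC[C@@H](C)[C@]1(C)CC=C | intermediate
8 | 9-{3-[(1S,6R)-1,2,6-trimethylcyclohex-2-en-1-yl]propyl}-9-borabicyclo[3.3.1]nonane | CC1=CCC[C@@H](C)[C@]1(C)CCCB1C2CCCC1CCC2 | intermediate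
9 | 3-[(1S,6R)-1,2,6-trimethylcyclohex-2-en-1-yl]propan-1-ol | CC1=CCC[C@@H](C)[C@]1(C)CCCO | intermediate
10 | 3-[(1S,6R)-1,2,6-trimethylcyclohex-2-en-1-yl]propanal | CC1=CCC[C@@H](C)[C@]1(C)CCC=O | intermediate
11 | (5R,6S)-6-(but-3-yn-1-yl)-1,5,6-trimethylcyclohex-1-ene | CC1=CCC[C@@H](C)[C@]1(C)CCC#C | intermediate
12 | tert-butyl(but-3-yn-1-yloxy)dimethylsilane | C#CCCO[Si](C)(C)C(C)(C)C | starting material
13 | {(1E)-4-{[tert-butyl(dimethyl)silyl]oxy}-2-methylbut-1-en-1-yl}dimethylalane | C[Al](C)/C=C(\C)CCO[Si](C)(C)C(C)(C)C | intermediate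
14 | lithium butyl{(1E)-4-{[tert-butyl(dimethyl)silyl]oxy}-2-methylbut-1-en-1-yl}dimethylalanate | [Li+].CCCC[Al-](C)(C)/C=C(\C)CCO[Si](C)(C)C(C)(C)C | intermediate
15 | (2E)-5-{[tert-butyl(dimethyl)silyl]oxy}-3-methylpent-2-en-1-ol | OC/C=C(\C)CCO[Si](C)(C)C(C)(C)C | intermediate
16 | tert-butyl{[(3E)-5-{[tert-butyl(diphenyl)silyl]oxy}-3-methylpent-3-en-1-yl]oxy}dimethylsilane | CC(C)(C)[Si](OC/C=C(\C)CCO[Si](C)(C)C(C)(C)C)(c1ccccc1)c1ccccc1 | intermediate
17 | (3E)-5-{[tert-butyl(diphenyl)silyl]oxy}-3-methylpent-3-en-1-ol | OCC/C(C)=C/CO[Si](c1ccccc1)(c1ccccc1)C(C)(C)C | intermediate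
18 | tert-butyl{[(2E)-5-iodo-3-methylpent-2-en-1-yl]oxy}diphenylsilane | ICC/C(C)=C/CO[Si](c1ccccc1)(c1ccccc1)C(C)(C)C | intermediate
19 | dimethyl{(1E)-2-methyl-4-[(1S,6R)-1,2,6-trimethylcyclohex-2-en-1-yl]but-1-en-1-yl}alane | CC1=CCC[C@@H](C)[C@]1(C)CC/C(C)=C/[Al](C)C | intermediate
20 | chloro{(1E)-2-methyl-4-[(1S,6R)-1,2,6-trimethylcyclohex-2-en-1-yl]but-1-en-1-yl}zinc | CC1=CCC[C@@H](C)[C@]1(C)CC/C(C)=C/[Zn]Cl | intermediate
21 | tert-butyl{[(2E,6E)-3,7-dimethyl-9-[(1S,6R)-1,2,6-trimethylcyclohex-2-en-1-yl]nona-2,6-dien-1-yl]oxy}diphenylsilane | CC1=CCC[C@@H](C)[C@]1(C)CC/C(C)=C/CC/C(C)=C/CO[Si](c1ccccc1)(c1ccccc1)C(C)(C)C | intermediate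
22 | (2E,6E)-3,7-dimethyl-9-[(1S,6R)-1,2,6-trimethylcyclohex-2-en-1-yl]nona-2,6-dien-1-ol | CC1=CCC[C@@H](C)[C@]1(C)CC/C(C)=C/CC/C(C)=C/CO | intermediate
23 | (5R,6S)-6-[(3E,7E)-9-bromo-3,7-dimethylnona-3,7-dien-1-yl]-1,5,6-trimethylcyclohex-1-ene | CC1=CCC[C@@H](C)[C@]1(C)CC/C(C)=C/CC/C(C)=C/CBr | intermediate
24 | hypotaurine (2-aminoethanesulfinic acid) | NCCS(=O)O | starting material
25 | hypotaurocyamine (2-guanidinoethanesulfinic acid) | N=C(N)NCCS(=O)O | intermediate
26 | Agelasidine C | CC1=CCC[C@@H](C)[C@]1(C)CC/C(C)=C/CC/C(C)=C/CS(=O)(=O)CCN=C(N)N | target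

**Step count and risks**

Total step count: 15. Longest linear sequence: 10 steps (steps 1–6, 11, 12, 13, 15).

Step 11 (bears the label). What may go wrong: β-hydride elimination of the homoallylpalladium intermediate, transfer of methyl instead of alkenyl, or incomplete Al→Zn exchange. The fallback uses known chemistry with reversed polarity in two operations. Setting out from 11, the same Zr-catalysed methylalumination is quenched with iodine (THF, −30 °C) to give the (E)-alkenyl iodide F1. Iodide 18 is converted by zinc insertion (Zn dust, LiCl, THF) into the homoallylzinc iodide F2. Pd(PPh3)4-catalysed Negishi coupling of F1 with F2 in THF at rt comes back to the route at 21; here the alkyl group is transferred onto an alkenylpalladium iodide, so no alkylpalladium halide has to survive before C–C bond formation.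

Step 1. What may go wrong: sluggish C-allylation of the hindered aluminium enolate, competing O-allylation or proton quench, and poor facial selectivity at C2. The fallback sets out from 1 and the same conjugate addition. The aluminium enolate 2 is O-acylated with allyl chloroformate to the allyl enol carbonate F3, which is isolated. Pd(PPh3)4-catalysed decarboxylative allylation (Tsuji allylation, THF, rt) regenerates the enolate as a π-allylpalladium ion pair; it should deliver the allyl group anti to the C3 methyl group and comes back to the route at 4.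

Step 15. What may go wrong: O-alkylation of the ambident sulfinate, SN2′ attack, poor solubility of the zwitterion and air oxidation of the sulfinate. The fallback sets out from 23 and 24. Hypotaurine 24 is N-protected (Boc2O, NaOH, H2O/dioxane) to sodium 2-[(tert-butoxycarbonyl)amino]ethanesulfinate F4, a salt soluble in DMF. S-alkylation of F4 with 23 gives the Boc-amino sulfone F5. Boc removal under non-protic conditions (TMSOTf, 2,6-lutidine, CH2Cl2, 0 °C; then MeOH) gives the amino sulfone F6. Guanidinylation with 1H-pyrazole-1-carboxamidine hydrochloride and i-Pr2NEt in DMF comes back to the route at 26.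

**Further compounds**

F1 | step 11 | (5R,6S)-6-[(3E)-4-iodo-3-methylbut-3-en-1-yl]-1,5,6-trimethylcyclohex-1-ene | CC1=CCC[C@@H](C)[C@]1(C)CC/C(C)=C/I
F2 | step 11 | {(3E)-5-{[tert-butyl(diphenyl)silyl]oxy}-3-methylpent-3-en-1-yl}zinc iodide | I[Zn]CC/C(C)=C/CO[Si](c1ccccc1)(c1ccccc1)C(C)(C)C
F3 | step 1 | (3R)-2,3-dimethylcyclohex-1-en-1-yl prop-2-en-1-yl carbonate | C=CCOC(=O)OC1=C(C)[C@H](C)CCC1
F4 | step 15 | sodium 2-[(tert-butoxycarbonyl)amino]ethanesulfinate | [Na+].CC(C)(C)OC(=O)NCCS(=O)[O-]
F5 | step 15 | tert-butyl N-(2-{[(2E,6E)-3,7-dimethyl-9-[(1S,6R)-1,2,6-trimethylcyclohex-2-en-1-yl]nona-2,6-dien-1-yl]sulfonyl}ethyl)carbamate | CC1=CCC[C@@H](C)[C@]1(C)CC/C(C)=C/CC/C(C)=C/CS(=O)(=O)CCNC(=O)OC(C)(C)C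
F6 | step 15 | 2-{[(2E,6E)-3,7-dimethyl-9-[(1S,6R)-1,2,6-trimethylcyclohex-2-en-1-yl]nona-2,6-dien-1-yl]sulfonyl}ethan-1-amine | CC1=CCC[C@@H](C)[C@]1(C)CC/C(C)=C/CC/C(C)=C/CS(=O)(=O)CCN
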